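**Plan**

- Retrosynthesis: the eight O–benzyl bonds are cut first, then the two bonds between each benzylic CH2 and its catechol ring, which leaves the methyl groups of two (R)-lactate esters. Next come the cyclobutane bonds C1–C4 and C2–C3 ([2+2] of a fumarate bis-lactate with an E-stilbene), and last the fumarate ester C–O bonds and the stilbene C=C.
- Forward: a McMurry coupling of two molecules of the protected aldehyde gives the stilbene, and fumaryl chloride is esterified at both ends with two molecules of tert-butyl (R)-lactate. The cyclobutane, the only ring made, arises in the photocycloaddition. The tert-butyl esters are then removed, both arms are arylated in one operation with two molecules of the aryl iodide, and the benzyl ethers are hydrogenolysed.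
- Enabling feature: in each arm the free CO2H sits on the oxygen-bearing CH whose other carbon substituent is the benzylic CH2, so that carbon is beta to the acid. As a CH3 in the lactate precursor it can be reached by carboxylate-bound palladium through a five-membered palladacycle (Pd–O–C–Cα–Cβ). The four-membered ring carries only ester carbonyls, which do not direct.
- Stereochemistry: the two arm centres (R) come unchanged from the lactate chiral pool. The relative configuration of the four ring centres (esters trans, aryls trans, each ester cis to its neighbouring aryl) comes from the stereospecific exciplex cycloaddition of two E-alkenes. The absolute ring configuration comes from separating the two ring diastereomers formed under the influence of the (R)-lactate arms.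

Key step: step 6

Assumption: the benzyl-protected aldehyde, the benzyl-protected arene and the tert-butyl (R)-lactate that open steps 1, 5 and 2 are bought as such.
Remark: the partly debenzylated species passed through in step 7 are a mixture of many isomers and carry no numbers.
Remark: steps 1, 2 and 6 each consume two molecules of one building block per molecule of product; the second molecule is entered as an atom source in the step.

**Route**

Step 1
Reactants: 1 3,4-bis(benzyloxy)benzaldehyde
Product: 2 (E)-1,2-bis[3,4-bis(benzyloxy)phenyl]ethene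
Conditions: 1 (2 equiv), TiCl4, Zn, THF, reflux; E isomer purified by recrystallisation
Reagents that add atoms: 3,4-bis(benzyloxy)benzaldehyde (second molecule of 1), O=Cc1ccc(OCc2ccccc2)c(OCc2ccccc2)c1
Why: McMurry homocoupling, in which low-valent titanium joins two molecules of the aryl aldehyde through a titanium pinacolate and deoxygenates it to the alkene, aromatic aldehydes giving mainly the E-stilbene and benzyl aryl ethers being inert to the reagent.

Step 2
Reactants: 3 tert-butyl (R)-lactate; 4 fumaryl chloride
Product: 6 bis[(R)-1-(tert-butoxycarbonyl)ethyl] fumarate, via fumaric monoester acid chloride 5 (not isolated)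
Conditions: 3 (2 equiv), pyridine, DMAP (catalytic), CH2Cl2, 0 °C to rt
Reagents that add atoms: tert-butyl (R)-lactate (second molecule of 3), C[C@@H](O)C(=O)OC(C)(C)C
Why: Pyridine-mediated twofold esterification of a secondary alcohol with a diacid dichloride, the first molecule of 3 giving 5 and the second giving 6, which touches no bond at the lactate stereocentre, so both (R) centres and the E double bond are carried through unchanged.

Step 3
Reactants: 6 bis[(R)-1-(tert-butoxycarbonyl)ethyl] fumarate; 2 (E)-1,2-bis[3,4-bis(benzyloxy)phenyl]ethene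
Product: 7 bis[(R)-1-(tert-butoxycarbonyl)ethyl] (1R,2R,3R,4R)-3,4-bis[3,4-bis(benzyloxy)phenyl]cyclobutane-1,2-dicarboxylate
Conditions: hν (medium-pressure Hg lamp, filter for λ > 330 nm), 6 in excess, degassed benzene, rt; chromatography and crystallisation to part the two ring diastereomers
Reagents that add atoms: none
Why: Stilbene–fumarate [2+2] photocycloaddition through the singlet exciplex, in which the selectively excited electron-rich stilbene stacks on the electron-poor fumarate with ester over aryl and collapses suprafacially on both E-alkenes; this sets the four ring centres in the esters-trans, aryls-trans, ester-cis-to-neighbouring-aryl pattern, while the (R)-lactate arms are the only source of facial bias, so the (1R,2R,3R,4R) isomer is separated from its (1S,2S,3S,4S) ring diastereomer and its configuration secured by X-ray crystallography.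

Step 4
Reactants: 7 bis[(R)-1-(tert-butoxycarbonyl)ethyl] (1R,2R,3R,4R)-3,4-bis[3,4-bis(benzyloxy)phenyl]cyclobutane-1,2-dicarboxylate
Product: 9 (1R,2R,3R,4R)-3,4-bis[3,4-bis(benzyloxy)phenyl]cyclobutane-1,2-dicarboxylic acid bis[(R)-1-carboxyethyl] ester, via mono-tert-butyl ester monoacid 8 (not isolated)
Conditions: TFA, Et3SiH, CH2Cl2, 0 °C to rt; evaporation
Reagents that add atoms: none
Why: Acidolysis of tert-butyl esters by loss of the tert-butyl cation, which Et3SiH reduces to isobutane before it can alkylate the electron-rich rings, while the secondary alkyl esters, the benzyl aryl ethers and all six stereocentres are not affected by brief cold TFA.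

Step 5
Reactants: 10 1,2-bis(benzyloxy)benzene
Product: 11 4-iodo-1,2-bis(benzyloxy)benzene
Conditions: N-iodosuccinimide, TFA (catalytic), MeCN, rt
Reagents that add atoms: N-iodosuccinimide, O=C1CCC(=O)N1I
Why: Electrophilic aromatic iodination with acid-activated N-iodosuccinimide, which enters the dialkoxy ring para to one ether oxygen (C4) as it does with veratrole, the unactivated benzyl rings staying untouched.

Step 6
Reactants: 9 (1R,2R,3R,4R)-3,4-bis[3,4-bis(benzyloxy)phenyl]cyclobutane-1,2-dicarboxylic acid bis[(R)-1-carboxyethyl] ester; 11 4-iodo-1,2-bis(benzyloxy)benzene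
Product: 13 (1R,2R,3R,4R)-3,4-bis[3,4-bis(benzyloxy)phenyl]cyclobutane-1,2-dicarboxylic acid bis{(R)-1-carboxy-2-[3,4-bis(benzyloxy)phenyl]ethyl} ester, via monoarylated diacid 12 (not isolated)
Conditions: Pd(OAc)2 (20 mol %), N-acetylglycine (40 mol %), Ag2CO3 (2 equiv), 11 (5 equiv), HFIP, 80 °C, sealed tube
Reagents that add atoms: 4-iodo-1,2-bis(benzyloxy)benzene (second molecule of 11), Ic1ccc(OCc2ccccc2)c(OCc2ccccc2)c1
Why: Proposed new method: each carboxylate of 9 binds divalent palladium and, with N-acetylglycine as internal base, the neighbouring methyl group undergoes concerted metalation–deprotonation to a five-membered palladacycle; oxidative addition of 11 gives an aryl tetravalent palladium species, reductive elimination forms the CH2–aryl bond, and Ag2CO3 takes up iodide and the proton, the cycle running once on each arm by way of 12 and so consuming two molecules of 11. The closest known reaction type is the ligand-enabled carboxylate-directed beta-methyl C(sp3)–H arylation of free alpha-substituted propionic acids (N-phthaloylalanine among them) together with the amide-directed arylation of O-protected lactic acid; a free O-acyl lactic acid, twice in one molecule, goes beyond it. No ring is closed in the product, the palladacycle being transient, and no stereocentre is created; the two lactate centres and the four ring centres are spectators that the weakly basic, non-nucleophilic medium should leave untouched, as it leaves the alpha-centre of protected alanines. The step needs site selectivity for the two methyl groups, and this is secured because they carry the only C–H bonds beta to a free acid, while the cyclobutane carbonyls are esters that do not direct and the ring C–H bonds would need larger, unfavoured palladacycles. It also needs mono-arylation, secured because after the first coupling only a benzylic methylene remains beta to each acid and methylene C–H bonds are not cleaved under these methyl-selective conditions. Loss of the beta-acyloxy group from the palladacycle is held back because the Pd–C and C–O bonds cannot become syn-coplanar within the five-membered ring.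

Step 7
Reactants: 13 (1R,2R,3R,4R)-3,4-bis[3,4-bis(benzyloxy)phenyl]cyclobutane-1,2-dicarboxylic acid bis{(R)-1-carboxy-2-[3,4-bis(benzyloxy)phenyl]ethyl} ester
Product: 14 (1R,2R,3R,4R)-3,4-bis(3,4-dihydroxyphenyl)cyclobutane-1,2-dicarboxylic acid bis[(R)-1-carboxy-2-(3,4-dihydroxyphenyl)ethyl] ester (CNP0163929.1)
Conditions: H2 (1 atm), palladium on carbon (Pd/C, 10 wt %), THF/MeOH, rt; filtration under argon, reversed-phase purification
Reagents that add atoms: none
Why: Hydrogenolysis of benzyl aryl ethers, which cleaves only the eight O–CH2Ph bonds because the lactate C–O bonds are homobenzylic and the cyclobutane is not opened at room temperature and one atmosphere, so all six stereocentres reach the target unchanged.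

**Compound list**

1 | 3,4-bis(benzyloxy)benzaldehyde | O=Cc1ccc(OCc2ccccc2)c(OCc2ccccc2)c1 | starting material
2 | (E)-1,2-bis[3,4-bis(benzyloxy)phenyl]ethene | O(Cc1ccccc1)c1ccc(/C=C/c2ccc(OCc3ccccc3)c(OCc3ccccc3)c2)cc1OCc1ccccc1 | intermediate
3 | tert-butyl (R)-lactate | C[C@@H](O)C(=O)OC(C)(C)C | starting material
4 | fumaryl chloride | O=C(Cl)/C=C/C(=O)Cl | starting material
5 | (R)-1-(tert-butoxycarbonyl)ethyl (E)-4-chloro-4-oxobut-2-enoate | CC(C)(C)OC(=O)[C@@H](C)OC(=O)/C=C/C(=O)Cl | intermediate
6 | bis[(R)-1-(tert-butoxycarbonyl)ethyl] fumarate | CC(C)(C)OC(=O)[C@@H](C)OC(=O)/C=C/C(=O)O[C@H](C)C(=O)OC(C)(C)C | intermediate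
7 | bis[(R)-1-(tert-butoxycarbonyl)ethyl] (1R,2R,3R,4R)-3,4-bis[3,4-bis(benzyloxy)phenyl]cyclobutane-1,2-dicarboxylate | O=C(O[C@H](C)C(=O)OC(C)(C)C)[C@H]1[C@H](C(=O)O[C@H](C)C(=O)OC(C)(C)C)[C@H](c2ccc(OCc3ccccc3)c(OCc3ccccc3)c2)[C@H]1c1ccc(OCc2ccccc2)c(OCc2ccccc2)c1 | intermediate
8 | (1R,2R,3R,4R)-3,4-bis[3,4-bis(benzyloxy)phenyl]cyclobutane-1,2-dicarboxylic acid 1-[(R)-1-carboxyethyl] 2-[(R)-1-(tert-butoxycarbonyl)ethyl] ester | O=C(O[C@H](C)C(=O)O)[C@H]1[C@H](C(=O)O[C@H](C)C(=O)OC(C)(C)C)[C@H](c2ccc(OCc3ccccc3)c(OCc3ccccc3)c2)[C@H]1c1ccc(OCc2ccccc2)c(OCc2ccccc2)c1 | intermediate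
9 | (1R,2R,3R,4R)-3,4-bis[3,4-bis(benzyloxy)phenyl]cyclobutane-1,2-dicarboxylic acid bis[(R)-1-carboxyethyl] ester | O=C(O[C@H](C)C(=O)O)[C@H]1[C@H](C(=O)O[C@H](C)C(=O)O)[C@H](c2ccc(OCc3ccccc3)c(OCc3ccccc3)c2)[C@H]1c1ccc(OCc2ccccc2)c(OCc2ccccc2)c1 | intermediate
10 | 1,2-bis(benzyloxy)benzene | c1ccc(OCc2ccccc2)c(OCc2ccccc2)c1 | starting material
11 | 4-iodo-1,2-bis(benzyloxy)benzene | Ic1ccc(OCc2ccccc2)c(OCc2ccccc2)c1 | intermediate
12 | (1R,2R,3R,4R)-3,4-bis[3,4-bis(benzyloxy)phenyl]cyclobutane-1,2-dicarboxylic acid 1-{(R)-1-carboxy-2-[3,4-bis(benzyloxy)phenyl]ethyl} 2-[(R)-1-carboxyethyl] ester | O=C(O[C@H](Cc1ccc(OCc2ccccc2)c(OCc2ccccc2)c1)C(=O)O)[C@H]1[C@H](C(=O)O[C@H](C)C(=O)O)[C@H](c2ccc(OCc3ccccc3)c(OCc3ccccc3)c2)[C@H]1c1ccc(OCc2ccccc2)c(OCc2ccccc2)c1 | intermediate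
13 | (1R,2R,3R,4R)-3,4-bis[3,4-bis(benzyloxy)phenyl]cyclobutane-1,2-dicarboxylic acid bis{(R)-1-carboxy-2-[3,4-bis(benzyloxy)phenyl]ethyl} ester | O=C(O[C@H](Cc1ccc(OCc2ccccc2)c(OCc2ccccc2)c1)C(=O)O)[C@H]1[C@H](C(=O)O[C@H](Cc2ccc(OCc3ccccc3)c(OCc3ccccc3)c2)C(=O)O)[C@H](c2ccc(OCc3ccccc3)c(OCc3ccccc3)c2)[C@H]1c1ccc(OCc2ccccc2)c(OCc2ccccc2)c1 | intermediate
14 | (1R,2R,3R,4R)-3,4-bis(3,4-dihydroxyphenyl)cyclobutane-1,2-dicarboxylic acid bis[(R)-1-carboxy-2-(3,4-dihydroxyphenyl)ethyl] ester | O=C(O[C@H](Cc1ccc(O)c(O)c1)C(=O)O)[C@H]1[C@H](C(=O)O[C@H](Cc2ccc(O)c(O)c2)C(=O)O)[C@H](c2ccc(O)c(O)c2)[C@H]1c1ccc(O)c(O)c1 | target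

**Count**

Total steps: 7. Longest linear sequence: 5 (step 1 or step 2, then steps 3, 4, 6 and 7).

**Steps most likely to fail**

1. Step 6 (bears the label). The carboxylate of an O-acyl lactic acid may hold palladium too weakly for the methyl C–H cleavage. The palladacycle may also shed the acyloxy group by beta-elimination, or the catalyst may die after one arm has coupled. Slow erosion of the lactate centres at 80 °C is a further danger.
Fallback with known chemistry, setting out from iodide 11 and coming back at target 14, in which the arm is built with its aryl group already in place. Iodide 11 is converted with iPrMgCl·LiCl (THF, 0 °C) into [3,4-bis(benzyloxy)phenyl]magnesium chloride F1. Under CuI catalysis (THF, −40 °C) this opens methyl (R)-glycidate (COC(=O)[C@H]1CO1) at its CH2 terminus to give methyl (R)-3-[3,4-bis(benzyloxy)phenyl]-2-hydroxypropanoate F2, the oxygen-bearing centre being untouched. LiOH in THF/H2O gives (R)-3-[3,4-bis(benzyloxy)phenyl]-2-hydroxypropanoic acid F3, and BnBr with Cs2CO3 in DMF gives benzyl (R)-3-[3,4-bis(benzyloxy)phenyl]-2-hydroxypropanoate F4. Acylation of two molecules of F4 with fumaryl chloride 4 as in step 2 gives bis{(R)-1-(benzyloxycarbonyl)-2-[3,4-bis(benzyloxy)phenyl]ethyl} fumarate F5. Irradiation with stilbene 2 as in step 3 and separation of the ring diastereomers gives the decabenzyl cyclobutane F6. Hydrogenolysis as in step 7 then cleaves the two benzyl esters and the eight benzyl ethers together and delivers 14.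

2. Step 3. The exciplex may discriminate poorly between the two faces of the fumarate, so that little of the wanted ring diastereomer forms. The bulky lactate esters may also slow the cycloaddition relative to E/Z isomerisation of both partners, stilbene dimerisation and carbonyl addition.
Fallback, setting out from stilbene 2 and coming back at 7, in which ring formation and attachment of the chiral arms are uncoupled. Stilbene 2 is irradiated under the same conditions with commercial di-tert-butyl fumarate (CC(C)(C)OC(=O)/C=C/C(=O)OC(C)(C)C) to give racemic di-tert-butyl 3,4-bis[3,4-bis(benzyloxy)phenyl]cyclobutane-1,2-dicarboxylate F7 of the same relative configuration. TFA and Et3SiH in CH2Cl2 give the racemic diacid F8. A twofold Mitsunobu esterification with two molecules of commercial tert-butyl (S)-lactate (C[C@H](O)C(=O)OC(C)(C)C; PPh3, DIAD, THF, 0 °C) then attaches both arms with inversion at the lactate carbon and without activating the ring carboxyl groups. Chromatographic separation of the two resulting diastereomers gives 7.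

3. Step 7. The hydrogenolysis may stall as partly deprotected, increasingly polar intermediates precipitate or bind the catalyst. Prolonged exposure may also lead to air oxidation of the freed catechols.
Fallback, setting out from 13 and coming back at 14: Lewis-acid debenzylation with BCl3 and pentamethylbenzene as cation scavenger in CH2Cl2 at −78 °C, followed by a methanol quench. This removes benzyl aryl ethers without hydrogen or metal and is known to spare esters.

**Further compounds**

F1 | step 6 | [3,4-bis(benzyloxy)phenyl]magnesium chloride | Cl[Mg]c1ccc(OCc2ccccc2)c(OCc2ccccc2)c1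
F2 | step 6 | methyl (R)-3-[3,4-bis(benzyloxy)phenyl]-2-hydroxypropanoate | COC(=O)[C@H](O)Cc1ccc(OCc2ccccc2)c(OCc2ccccc2)c1
F3 | step 6 | (R)-3-[3,4-bis(benzyloxy)phenyl]-2-hydroxypropanoic acid | OC(=O)[C@H](O)Cc1ccc(OCc2ccccc2)c(OCc2ccccc2)c1
F4 | step 6 | benzyl (R)-3-[3,4-bis(benzyloxy)phenyl]-2-hydroxypropanoate | O=C(OCc1ccccc1)[C@H](O)Cc1ccc(OCc2ccccc2)c(OCc2ccccc2)c1
F5 | step 6 | bis{(R)-1-(benzyloxycarbonyl)-2-[3,4-bis(benzyloxy)phenyl]ethyl} fumarate | O=C(/C=C/C(=O)O[C@H](Cc1ccc(OCc2ccccc2)c(OCc2ccccc2)c1)C(=O)OCc1ccccc1)O[C@H](Cc1ccc(OCc2ccccc2)c(OCc2ccccc2)c1)C(=O)OCc1ccccc1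
F6 | step 6 | bis{(R)-1-(benzyloxycarbonyl)-2-[3,4-bis(benzyloxy)phenyl]ethyl} (1R,2R,3R,4R)-3,4-bis[3,4-bis(benzyloxy)phenyl]cyclobutane-1,2-dicarboxylate | O=C(O[C@H](Cc1ccc(OCc2ccccc2)c(OCc2ccccc2)c1)C(=O)OCc1ccccc1)[C@H]1[C@H](C(=O)O[C@H](Cc2ccc(OCc3ccccc3)c(OCc3ccccc3)c2)C(=O)OCc2ccccc2)[C@H](c2ccc(OCc3ccccc3)c(OCc3ccccc3)c2)[C@H]1c1ccc(OCc2ccccc2)c(OCc2ccccc2)c1
F7 | step 3 | racemic di-tert-butyl (1R*,2R*,3R*,4R*)-3,4-bis[3,4-bis(benzyloxy)phenyl]cyclobutane-1,2-dicarboxylate (one enantiomer drawn) | CC(C)(C)OC(=O)[C@H]1[C@H](C(=O)OC(C)(C)C)[C@H](c2ccc(OCc3ccccc3)c(OCc3ccccc3)c2)[C@H]1c1ccc(OCc2ccccc2)c(OCc2ccccc2)c1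
F8 | step 3 | racemic (1R*,2R*,3R*,4R*)-3,4-bis[3,4-bis(benzyloxy)phenyl]cyclobutane-1,2-dicarboxylic acid (one enantiomer drawn) | OC(=O)[C@H]1[C@H](C(=O)O)[C@H](c2ccc(OCc3ccccc3)c(OCc3ccccc3)c2)[C@H]1c1ccc(OCc2ccccc2)c(OCc2ccccc2)c1
F0 | step 7 | none | none
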